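The vessel is closed, stirred and held at one temperature, so the incoming ligand charged can stand free or sit on a complex.

| flask | starting complex | incoming ligand | temperature | remark | time |
|---|---|---|---|---|---|
| Sunday's | 11 mM | 1.8 equiv | 25 °C | run made earlier |  |
| Thursday's | 11 mM | 2.9 equiv | 44 °C | run made earlier |  |
| Wednesday's | 5.5 mM | 1.3 equiv | 25 °C | run made earlier |  |
| noon | 11 mM | 1.30 equiv | 48 °C |  | 4.0 d |
| winter | 11 mM | 1.30 equiv | 40 °C |  | 4.0 d |

- Sunday's (time / d: complex with two exchanged / %, complex with one exchanged / %, starting complex / %): 1.25: 23, 27, 36; 2.50: 29, 27, 26; 4.00: 31, 27, 23; 6.00: 36, 27, 20; 8.00: 37, 25, 13; 10.0: 43, 24, 12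
- Thursday's (time / d: complex with two exchanged / %, complex with one exchanged / %, starting complex / %): 0.250: 27, 43, 18; 0.833: 46, 35, 5; 1.25: 51, 29, 6; 2.08: 68, 23, 3; 3.00: 75, 15, 1; 4.00: 80, 11, 3; 5.00: 87, 11, 1
- Wednesday's (time / d: complex with two exchanged / %, complex with one exchanged / %, starting complex / %): 0.833: 4, 21, 64; 1.67: 14, 19, 45; 2.50: 20, 26, 37; 5.00: 24, 26, 26; 10.0: 34, 21, 17

(scatter of a reading: 2 percentage points)

- which of these there is most of at the end, counted by the starting complex in it, noon (starting complex / complex with two exchanged / complex with one exchanged)
- which of these there is most of at the end, counted by the starting complex in it, winter (starting complex / complex with two exchanged / complex with one exchanged)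
- the largest of these amounts at the end, in percent of the starting complex charged, noon
- the largest of these amounts at the end, in percent of the starting complex charged, winter



*Which reagent is short?* The incoming ligand is the limiting reagent: noon and winter each get 1.30 equiv, while complete double exchange takes two equivalents.

*What do you reckon with?* Let a and b be the complex with one exchanged and the complex with two exchanged, as fractions of the starting complex charged, and E the equivalents charged. Wednesday's run at 10.0 d has a + 2 b = 0.890 equivalents on complexes from 1.3 equiv, so φ = 68.5%. Here φ, the spent share, is (a + 2 b)/E, the part of the incoming ligand charged that sits on complexes.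

*And your number?* I take a = 26%, a Wednesday reading, as an assumption. With φ at its Wednesday value, b = 31.5%, and with φ complete, b = 52.0%. The lower end stands above a, but at Wednesday's φ that order holds just while a stays below 29.7%, and my a is an assumption. The balance sets no bound on the starting complex, so against it I set two readings, Wednesday's 17% at 10.0 d and Thursday's 5% at 0.833 d, both lower than the lower end. As a judgement from these, not a bound, I commit to the complex with two exchanged as the leader in both flasks, somewhere in that band.

*Why should 4.0 d be enough?* Thursday's run at 44 °C, with 2.9 equiv, already had 1.27 equivalents on complexes at 0.833 d.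

*But Wednesday's last row sums to 72.0%. Where is the rest?* I cannot read that. φ holds only if the missing part carries no incoming ligand, which is my assumption.

The forecast gives complex with two exchanged at 44% for noon and complex with two exchanged at 42% for winter: “The lead is modest, and ligand shortage caps it.” Those figures come from its equilibrium balance, and my band is a separate range.

The flask gives complex with two exchanged at 43.7% at noon and complex with two exchanged at 37.2% in winter.

    starting complex + incoming ligand ⇌ leaving ligand + complex with one exchanged (K = 0.890, k = 0.00340 L mol⁻¹ s⁻¹, Ea = 78.0 kJ mol⁻¹, ΔH = 21.0 kJ mol⁻¹)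
    complex with one exchanged + incoming ligand ⇌ leaving ligand + complex with two exchanged (K = 0.270, k = 0.00600 L mol⁻¹ s⁻¹, Ea = 64.0 kJ mol⁻¹, ΔH = −38.0 kJ mol⁻¹)
    leaving ligand → by-product carried off (k = 1.80 × 10⁻⁵ s⁻¹, Ea = 97.0 kJ mol⁻¹)
    starting complex ⇌ dormant form (K = 1.80, k = 1.50 × 10⁻⁵ s⁻¹, Ea = 113 kJ mol⁻¹, ΔH = 6.00 kJ mol⁻¹)
    (constants at 40 °C)

At noon, 14.8% of the starting complex stands as the dormant form at 4.00 d. Noon's φ is 93.4%, above Wednesday's 68.5%, with 6.6% of the incoming ligand free. In the neighbour flask, winter with 3.20 equiv, φ is 53.0%, with 77.2% as the complex with two exchanged and 47% of the incoming ligand free.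

The numbers in the tables stem from a simulated flask for an exercise; noise was put on by code.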